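## Retrosynthetic overview

1. Target 4 ⇒ cyclohexene 2: take off the vicinal Cl/Br pair (anti addition in which chlorine is the electrophile and bromide ends on the tertiary carbon).
2. 2 ⇒ (–)-α-bisabolol 1: cut the O–C(CH3)2 bond of the oxane (6-endo bromoetherification; C–O and C–Br are made together).
3. Ring order: the carbocycle and both carbinol-side stereocentres come with 1; the oxane ring is closed in step 1; step 2 adds the two halogens to the carbocycle.

Assumption: commercial (–)-α-bisabolol (levomenol) is the (2S,1′S) enantiomer; the target read from the SMILES is (3R,6S)-3-bromo-6-[(1S,3R,4R)-4-bromo-3-chloro-4-methylcyclohexyl]-2,2,6-trimethyloxane, with Br and Cl trans-diaxial on the cyclohexane, Br cis and Cl trans to the oxanyl group.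

## Route

Step 1
Reactants: 1 (–)-α-bisabolol
Product: 2 (3R,6S)-3-bromo-2,2,6-trimethyl-6-[(1S)-4-methylcyclohex-3-en-1-yl]oxane
Conditions: NBS (1.05 equiv), HFIP, 4 Å MS, 0 °C, dark
Reagents that add atoms: N-bromosuccinimide (NBS), O=C1CCC(=O)N1Br
Why: Bromonium-induced 6-endo (Markovnikov) bromoetherification of a γ,δ-unsaturated tertiary alcohol, a known closure for 3-bromo-2,2,6-trimethyloxanes: the hydroxyl opens the bromonium ion of the prenyl-type alkene at its tertiary carbon through a chair transition state with the cyclohexenyl group and the bromine both equatorial, which sets C3 as R (Br trans to the cyclohexenyl group), while the bromonium ion of the ring alkene has no nucleophile in easy reach and gives its bromine back.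

Step 2
Reactants: 2 (3R,6S)-3-bromo-2,2,6-trimethyl-6-[(1S)-4-methylcyclohex-3-en-1-yl]oxane
Product: 4 (3R,6S)-3-bromo-6-[(1S,3R,4R)-4-bromo-3-chloro-4-methylcyclohexyl]-2,2,6-trimethyloxane, via formamidinium saccharinate 3 (not isolated)
Conditions: N-chlorosaccharin (1.05 equiv), Ph3P=S (5 mol %), DMF/CH2Cl2 1:4, –40 °C; then LiBr (3 equiv), –40 to 0 °C
Reagents that add atoms: N-chlorosaccharin, O=C1N(Cl)S(=O)(=O)c2ccccc12; lithium bromide, [Li+].[Br-]; N,N-dimethylformamide, CN(C)C=O (its atoms stay in 3 only)
Why: Proposed new method: a chloronium-first, DMF-relayed anti-bromochlorination. Free bromide cannot be present with a chlorine electrophile (it would be oxidised and add as Br+/Cl–, putting Cl on the tertiary carbon), so chlorine is transferred first (N-chlorosaccharin, Ph3P=S as a reversible Lewis-base shuttle) to the ring alkene on the face anti to the oxanyl group, which is the face of axial attack at the CH carbon of the half-chair. That chloriranium ion is the only one that can be opened trans-diaxially at the tertiary carbon, and the oxygen of DMF does so to give the O-alkyl formamidinium salt 3; the wrong-face ion is handed back through the shuttle. Once the chlorine electrophile is used up, LiBr is added: the tertiary C–O bond ionises with anchimeric help from the antiperiplanar axial chlorine and bromide reopens the same chloriranium ion at the tertiary carbon. C–Br thus forms with net retention, which sets both new centres (3R,4R) with Cl on the secondary and Br on the tertiary carbon. The closest known reaction types are the cohalogenation of alkenes by N-haloimides in DMF (halo-formyloxylation) and the Vilsmeier-type deoxybromination of alcohols through alkoxymethyleneiminium bromides.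

## Compound list

1 | (–)-α-bisabolol, (2S)-6-methyl-2-[(1S)-4-methylcyclohex-3-en-1-yl]hept-5-en-2-ol | CC(C)=CCC[C@](C)(O)[C@H]1CCC(C)=CC1 | starting material
2 | (3R,6S)-3-bromo-2,2,6-trimethyl-6-[(1S)-4-methylcyclohex-3-en-1-yl]oxane (Br equatorial, trans to the cyclohexenyl group) | CC1(C)O[C@](C)([C@H]2CCC(C)=CC2)CC[C@H]1Br | intermediate
3 | N-[[(1R,2R,4S)-4-[(2S,5R)-5-bromo-2,6,6-trimethyloxan-2-yl]-2-chloro-1-methylcyclohexyl]oxymethylidene]-N-methylmethanaminium saccharinate (O-alkylated DMF; C–O axial and cis to the oxanyl group, Cl axial and trans to it) | CC1(C)O[C@](C)([C@H]2CC[C@@](C)(OC=[N+](C)C)[C@H](Cl)C2)CC[C@H]1Br.O=C1[N-]S(=O)(=O)c2ccccc12 | intermediate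
4 | (3R,6S)-3-bromo-6-[(1S,3R,4R)-4-bromo-3-chloro-4-methylcyclohexyl]-2,2,6-trimethyloxane (CNP0182923.1) | CC1(C)O[C@](C)([C@H]2CC[C@@](C)(Br)[C@H](Cl)C2)CC[C@H]1Br | target

## Step count and risks

Total step count: 2. Longest linear sequence: 2. The route has only these two steps, so both are ranked, the more fragile first; there is no third step.

Step 2 (the proposed new step). Risks: chlorine transfer to the wrong face, ene-type allylic chlorination instead of capture by DMF, and partial loss of configuration in the bromide substitution. The fallback uses known chemistry and sets out from 2. NBS in acetone–water at 0 °C gives, through the reversibly formed bromonium ion, bromohydrin F1 (water at the tertiary carbon, bromine anti to the oxanyl group, trans-diaxial, as known for limonene-type cyclohexenes). NaOH in methanol closes it to epoxide F2, with the oxygen cis to the oxanyl group. Li2CuCl4 in THF opens F2 trans-diaxially at the secondary carbon to chlorohydrin F3. TMSBr in CH2Cl2 at –20 °C then turns the tertiary hydroxyl into the bromide with retention through the chloriranium ion, and the fallback comes back to the route at 4.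

Step 1. Risks: 5-exo closure to the oxolane, the C3 epimer, and bromination of the ring alkene. The fallback sets out from 1 and lets the ring close 5-exo on purpose (NBS, CH2Cl2, –78 to 0 °C) to oxolane F4, separated from its C2 epimer. Catalytic ZnBr2 in CH2Cl2 (0 °C to room temperature) then expands the ring through the bicyclic oxiranium ion: oxygen shifts to the tertiary carbon and bromide returns to the secondary carbon with inversion. This gives the same C3 configuration as direct 6-endo closure of the same bromonium ion, and the fallback comes back to the route at 2.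

## Further compounds

F1 | step 2 | (1R,2R,4S)-2-bromo-4-[(2S,5R)-5-bromo-2,6,6-trimethyloxan-2-yl]-1-methylcyclohexan-1-ol | CC1(C)O[C@](C)([C@H]2CC[C@@](C)(O)[C@H](Br)C2)CC[C@H]1Br
F2 | step 2 | (1R,4S,6S)-4-[(2S,5R)-5-bromo-2,6,6-trimethyloxan-2-yl]-1-methyl-7-oxabicyclo[4.1.0]heptane | CC1(C)O[C@](C)([C@H]2CC[C@@]3(C)O[C@H]3C2)CC[C@H]1Br
F3 | step 2 | (1R,2R,4S)-4-[(2S,5R)-5-bromo-2,6,6-trimethyloxan-2-yl]-2-chloro-1-methylcyclohexan-1-ol | CC1(C)O[C@](C)([C@H]2CC[C@@](C)(O)[C@H](Cl)C2)CC[C@H]1Br
F4 | step 1 | (2S,5S)-2-(2-bromopropan-2-yl)-5-methyl-5-[(1S)-4-methylcyclohex-3-en-1-yl]oxolane | CC(C)(Br)[C@@H]1CC[C@](C)(O1)[C@H]2CCC(C)=CC2
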